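**Retrosynthetic overview**
- The oxepene is opened at the O1–C9a bond: the last step is an intramolecular Markovnikov hydroalkoxylation of an exocyclic olefin on the bromocyclohexane by a bromohydrin hydroxyl (C–O bond, sets C9a).
- The bromohydrin (C2) comes from an α′-bromo enone by oxazaborolidine reduction.
- The bromocyclohexane (ring A, C5a and C7) comes from an acyclic (3Z,6Z)-triene bromoketone by enantioselective bromonium cyclization of its (Z)-neryl unit.
- The bromoketone comes from a skipped enynoate by cis-hydroalumination/hydroxymethylation and bromomethyllithium homologation.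
- The enynoate comes from neryl bromide (from nerol) and methyl propiolate. Ring order: carbocycle first, oxepene second.

Assumption: the SMILES is read literally; its (5aR,9aS) ring fusion is cis, with Br trans to the C5a side chain, which is the pattern a (Z)-trisubstituted olefin delivers, so nerol and not geraniol is the starting terpene.

**Step 1**
Reactants: 1 nerol, (2Z)-3,7-dimethylocta-2,6-dien-1-ol
Product: 2 neryl bromide, (2Z)-1-bromo-3,7-dimethylocta-2,6-diene
Conditions: PBr3 (0.4 equiv), Et2O, −10 °C
Reagents that add atoms: phosphorus tribromide, BrP(Br)Br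
Why: bromide displaces the activated phosphite ester at the primary allylic carbon in an SN2 sense at low temperature (PBr3 bromination of an allylic alcohol), which keeps the (2Z) olefin.

**Step 2**
Reactants: 2 neryl bromide; 3 methyl propiolate
Product: 4 methyl (5Z)-6,10-dimethylundeca-5,9-dien-2-ynoate
Conditions: CuI (10 mol %), K2CO3, DMF, 25 °C
Reagents that add atoms: none
Why: the copper acetylide of the acidic propiolate C–H substitutes the primary allylic bromide at its unsubstituted end (Jeffery-type copper-catalysed allyl–alkynyl coupling) with retention of the (Z) olefin.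

**Step 3**
Reactants: 4 methyl (5Z)-6,10-dimethylundeca-5,9-dien-2-ynoate
Product: 6 methyl (2Z,5Z)-2-(hydroxymethyl)-6,10-dimethylundeca-2,5,9-trienoate, via vinylalane 5 (not isolated)
Conditions: iBu2AlH (1.3 equiv), NMO (2 equiv), THF, 0 °C; then monomeric CH2O (from paraformaldehyde), 0 → 25 °C; aqueous Rochelle salt
Reagents that add atoms: formaldehyde, C=O
Why: cis-hydroalumination of the ynoate (hydride to the β-carbon, aluminium to the α-carbon; vinylalumination) followed by addition of the C–Al bond to formaldehyde with retention places H and CH2OH cis, so the allylic chain ends cis to the ester (2Z), the geometry the seven-membered ring needs.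

**Step 4**
Reactants: 6 methyl (2Z,5Z)-2-(hydroxymethyl)-6,10-dimethylundeca-2,5,9-trienoate
Product: 8 (3Z,6Z)-1-bromo-3-(hydroxymethyl)-7,11-dimethyldodeca-3,6,10-trien-2-one, via tetrahedral dilithium adduct 7 (not isolated)
Conditions: CH2Br2 (3 equiv), MeLi·LiBr (3.2 equiv), THF/Et2O, −78 °C; AcOH, −78 °C
Reagents that add atoms: dibromomethane, BrCBr
Why: bromomethyllithium made in the presence of the ester adds once to the carbonyl (halomethyllithium homologation of an ester), and the alkoxide-chelated tetrahedral adduct collapses to the bromomethyl ketone only on the cold acidic quench, so no stereocentre is made and the (3Z) olefin is kept.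

**Step 5**
Reactants: 8 (3Z,6Z)-1-bromo-3-(hydroxymethyl)-7,11-dimethyldodeca-3,6,10-trien-2-one
Product: 9 (3Z)-1-bromo-5-[(1S,3S)-3-bromo-2,2-dimethyl-6-methylidenecyclohexyl]-3-(hydroxymethyl)pent-3-en-2-one
Conditions: DBDMH (0.55 equiv), 3,3′-bis(2,4,6-triisopropylphenyl)-1,1′-binaphthyl-2,2′-diyl N-triflylthiophosphoramide [(ArO)2P(=S)NHSO2CF3] (10 mol %) of the handedness that delivers (1S,3S)-9, toluene/CH2Cl2 1:1, −78 °C
Reagents that add atoms: 1,3-dibromo-5,5-dimethylhydantoin, CC1(C)N(Br)C(=O)N(Br)C1=O
Why: Proposed new method: the P=S group of the chiral thiophosphoramide takes Br+ from DBDMH while its acidic N–H holds the hydantoin anion, so a sulfur-bound bromenium is delivered to the Si face of C10 of 8, and the bromonium is opened by the (6Z) olefin through a chair transition state with the C–Br bond equatorial and the side chain axial, which sets the bromine-bearing carbon (S) and the neighbouring ring CH (S) trans-1,3 to each other before the hydantoin anion removes a methyl proton from the tertiary cation, the closest known reaction being the thiophosphoramide/DBDMH-catalysed enantioselective bromonium polyene cyclization of aryl-terminated homogeranyl substrates, here extended to an olefin-terminated neryl substrate that ends by elimination.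

**Step 6**
Reactants: 9 (3Z)-1-bromo-5-[(1S,3S)-3-bromo-2,2-dimethyl-6-methylidenecyclohexyl]-3-(hydroxymethyl)pent-3-en-2-one
Product: 10 (2R,3Z)-1-bromo-5-[(1S,3S)-3-bromo-2,2-dimethyl-6-methylidenecyclohexyl]-3-(hydroxymethyl)pent-3-en-2-ol
Conditions: (R)-2-methyl-CBS-oxazaborolidine [(3aR)-1-methyl-3,3-diphenyltetrahydro-1H,3H-pyrrolo[1,2-c][1,3,2]oxazaborole] (20 mol %), catecholborane (2.5 equiv), toluene, −78 °C; MeOH, then pH 7 buffer
Reagents that add atoms: none
Why: Corey–Bakshi–Shibata 1,2-reduction in which the trisubstituted alkenyl group is the large and CH2Br the small substituent, so the (R)-catalyst gives the (2R) bromohydrin (the sense known for α-halo aryl and alkenyl ketones), and catecholborane at −78 °C leaves the exocyclic olefin and both C–Br bonds untouched.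

**Step 7**
Reactants: 10 (2R,3Z)-1-bromo-5-[(1S,3S)-3-bromo-2,2-dimethyl-6-methylidenecyclohexyl]-3-(hydroxymethyl)pent-3-en-2-ol
Product: 11 [(2R,5aR,7S,9aS)-7-bromo-2-(bromomethyl)-6,6,9a-trimethyl-2,5,5a,6,7,8,9,9a-octahydro-1-benzoxepin-3-yl]methanol
Conditions: (R,R)-N,N′-bis(3,5-di-tert-butylsalicylidene)-1,2-cyclohexanediaminocobalt (divalent cobalt, 5 mol %), N-fluoro-2,4,6-trimethylpyridinium tetrafluoroborate (1.5 equiv), (HMe2Si)2O (1.5 equiv), PhCF3, 0.01 M, 0 → 25 °C
Reagents that add atoms: none
Why: Proposed new method: hydrogen-atom transfer from the cobalt hydride to the exocyclic CH2 gives the tertiary radical, which is oxidised to the tertiary cation (radical–polar crossover) and trapped by the C2 hydroxyl, and because that hydroxyl is tied through the (Z) olefin to the ring side chain it can reach the cationic carbon only from the face of that chain, closing the seven-membered ether with cis ring fusion (9aS) while the CH2OH on the far side of the olefin cannot reach, the closest known reaction being cobalt–salen Markovnikov intramolecular hydroalkoxylation of unactivated olefins to five- and six-membered ethers, not yet shown for a seven-membered tertiary ether of this kind.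

**Compound list**
1 | nerol, (2Z)-3,7-dimethylocta-2,6-dien-1-ol | CC(C)=CCC/C(C)=C\CO | starting material
2 | neryl bromide, (2Z)-1-bromo-3,7-dimethylocta-2,6-diene | CC(C)=CCC/C(C)=C\CBr | intermediate
3 | methyl propiolate | C#CC(=O)OC | starting material
4 | methyl (5Z)-6,10-dimethylundeca-5,9-dien-2-ynoate | COC(=O)C#CC/C=C(C)\CCC=C(C)C | intermediate
5 | vinylalane, methyl (2E,5Z)-2-(diisobutylalumanyl)-6,10-dimethylundeca-2,5,9-trienoate | COC(=O)/C(=C\C/C=C(C)\CCC=C(C)C)[Al](CC(C)C)CC(C)C | intermediate
6 | methyl (2Z,5Z)-2-(hydroxymethyl)-6,10-dimethylundeca-2,5,9-trienoate | COC(=O)/C(CO)=C\C/C=C(C)\CCC=C(C)C | intermediate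
7 | tetrahedral dilithium adduct, dilithium (3Z,6Z)-1-bromo-2-methoxy-7,11-dimethyl-3-(oxidomethyl)dodeca-3,6,10-trien-2-olate | [Li+].[Li+].COC([O-])(CBr)/C(C[O-])=C\C/C=C(C)\CCC=C(C)C | intermediate
8 | (3Z,6Z)-1-bromo-3-(hydroxymethyl)-7,11-dimethyldodeca-3,6,10-trien-2-one | BrCC(=O)/C(CO)=C\C/C=C(C)\CCC=C(C)C | intermediate
9 | (3Z)-1-bromo-5-[(1S,3S)-3-bromo-2,2-dimethyl-6-methylidenecyclohexyl]-3-(hydroxymethyl)pent-3-en-2-one | CC1(C)[C@@H](C/C=C(CO)\C(=O)CBr)C(=C)CC[C@@H]1Br | intermediate
10 | (2R,3Z)-1-bromo-5-[(1S,3S)-3-bromo-2,2-dimethyl-6-methylidenecyclohexyl]-3-(hydroxymethyl)pent-3-en-2-ol | CC1(C)[C@@H](C/C=C(CO)\[C@H](CBr)O)C(=C)CC[C@@H]1Br | intermediate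
11 | [(2R,5aR,7S,9aS)-7-bromo-2-(bromomethyl)-6,6,9a-trimethyl-2,5,5a,6,7,8,9,9a-octahydro-1-benzoxepin-3-yl]methanol | CC1(C)[C@H]2CC=C(CO)[C@H](CBr)O[C@@]2(C)CC[C@@H]1Br | target

**Step count and risks**
Total steps: 7. Longest linear sequence: 7 (1 → 11).

Steps most likely to fail:

Step 5 (proposed new method). The catalyst has only been shown with aryl terminators, so the ee, the face sense and the yield on this substrate are open; whichever catalyst antipode delivers 9 as drawn is used. Endocyclic olefin isomers from proton loss would converge on the same tertiary radical in step 7. The fallback sets out from 8. Racemic bromonium cyclization with Et2SBr·SbBrCl5 in MeNO2 at −25 °C gives 9 as the racemate, that is 9 together with its mirror image (3Z)-1-bromo-5-[(1R,3R)-3-bromo-2,2-dimethyl-6-methylidenecyclohexyl]-3-(hydroxymethyl)pent-3-en-2-one F1. The reagent-controlled oxazaborolidine reduction of step 6 then gives 10 and, from F1, the diastereomer (2R,3Z)-1-bromo-5-[(1R,3R)-3-bromo-2,2-dimethyl-6-methylidenecyclohexyl]-3-(hydroxymethyl)pent-3-en-2-ol F2. These are diastereomers and are separated on silica, so the fallback comes back to the route at 10, with at most half of the material.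

Step 7 (proposed new method). Seven-membered closure may be slower than olefin isomerisation or hydrogen-atom transfer to the side-chain olefin. The fallback sets out from 10. Intramolecular alkoxymercuration with Hg(OCOCF3)2 in CH2Cl2 at −20 °C (Markovnikov, same tether-controlled cis closure) gives [(2R,5aR,7S,9aS)-7-bromo-2-(bromomethyl)-3-(hydroxymethyl)-6,6-dimethyl-2,5,5a,6,7,8,9,9a-octahydro-1-benzoxepin-9a-yl]methylmercury trifluoroacetate F3. Reductive demercuration with NaBH4 in THF/aqueous NaOH at 0 °C comes back to the route at 11.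

Step 3. Hydroalumination may compete with ester reduction or isomerisation of the skipped enynoate, and formaldehyde is a sluggish partner. The fallback sets out from 2. Copper-catalysed coupling with propargyl alcohol (CuI, K2CO3, DMF) gives (5Z)-6,10-dimethylundeca-5,9-dien-2-yn-1-ol F4. Hydroxyl-directed trans-hydrostannation ([Cp*RuCl]4, Bu3SnH, CH2Cl2) gives (2Z,5Z)-6,10-dimethyl-2-(tributylstannyl)undeca-2,5,9-trien-1-ol F5. Iododestannylation (I2, CH2Cl2, 0 °C) gives (2Z,5Z)-2-iodo-6,10-dimethylundeca-2,5,9-trien-1-ol F6. Methoxycarbonylation (Pd(PPh3)4, CO 1 atm, Et3N, MeOH, 50 °C) comes back to the route at 6.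

**Further compounds**
F1 | step 5 | (3Z)-1-bromo-5-[(1R,3R)-3-bromo-2,2-dimethyl-6-methylidenecyclohexyl]-3-(hydroxymethyl)pent-3-en-2-one | CC1(C)[C@H](C/C=C(CO)\C(=O)CBr)C(=C)CC[C@H]1Br
F2 | step 5 | (2R,3Z)-1-bromo-5-[(1R,3R)-3-bromo-2,2-dimethyl-6-methylidenecyclohexyl]-3-(hydroxymethyl)pent-3-en-2-ol | CC1(C)[C@H](C/C=C(CO)\[C@H](CBr)O)C(=C)CC[C@H]1Br
F3 | step 7 | [(2R,5aR,7S,9aS)-7-bromo-2-(bromomethyl)-3-(hydroxymethyl)-6,6-dimethyl-2,5,5a,6,7,8,9,9a-octahydro-1-benzoxepin-9a-yl]methylmercury trifluoroacetate | CC1(C)[C@H]2CC=C(CO)[C@H](CBr)O[C@@]2(C[Hg]OC(=O)C(F)(F)F)CC[C@@H]1Br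
F4 | step 3 | (5Z)-6,10-dimethylundeca-5,9-dien-2-yn-1-ol | OCC#CC/C=C(C)\CCC=C(C)C
F5 | step 3 | (2Z,5Z)-6,10-dimethyl-2-(tributylstannyl)undeca-2,5,9-trien-1-ol | OC/C(=C/C/C=C(C)\CCC=C(C)C)[Sn](CCCC)(CCCC)CCCC
F6 | step 3 | (2Z,5Z)-2-iodo-6,10-dimethylundeca-2,5,9-trien-1-ol | OC/C(I)=C/C/C=C(C)\CCC=C(C)C
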